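From the constants I take how long target lives once formed, and set that against how long target has been forming.

    substrate + coupling partner → intermediate (k1 = 0.0077 L mol⁻¹ min⁻¹)
    second reagent + intermediate → target (k2 = 0.0053 L mol⁻¹ min⁻¹)
    target ⇌ isomer of the product (K3 = 1.8, k3 = 6.4 × 10⁻⁴ min⁻¹)
    substrate + target → side product (k4 = 0.0033 L mol⁻¹ min⁻¹)

| setting | Monday's | Thursday's | Friday's | Saturday's |
|---|---|---|---|---|
| substrate | 0.10 M | 0.10 M | 0.10 M | 0.10 M |
| coupling partner | 0.0600 M | 0.0600 M | 0.0600 M | 0.0600 M (fed, over 2.40 d) |
| second reagent | 0.100 M | 0.100 M | 0.100 M | 0.100 M |
| time | 3.0 d |  | 3.0 d | 3.0 d |
| remark | plug flow through a tube for 3.0 d, no back-mixing | one stirred flow tank at steady state, fed with the mixture as stated, mean residence time 3.0 d | a closed flask charged with all of it at once and left for 3.0 d | a stirred flask in which coupling partner is dosed at a steady rate over 2.40 d without added volume, worked up at 3.0 d |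

- the set-up with the highest share of target in all that became target or isomer of the product or side product, at the outlet or at the end ("none" if the first two lie within 2 percentage points) (Monday's / Thursday's / Friday's / Saturday's / none)
- share of target in all that became target or isomer of the product or side product, at the outlet or at the end, Monday's
- share of target in all that became target or isomer of the product or side product, at the outlet or at the end, Thursday's
- share of target in all that became target or isomer of the product or side product, at the outlet or at the end, Friday's
- share of target in all that became target or isomer of the product or side product, at the outlet or at the end, Saturday's

- in percentages every species weighs as the substrate in it: one side product counts as two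
- the stated concentrations are those of everything mixed, before any reaction; amounts are the same in each set-up
- the feed brings no volume worth counting
- run time (Monday's): 3.0 d

Target leaves by isomerisation, rate constant 6.4 × 10⁻⁴ min⁻¹, and by the side reaction, pseudo-first-order in target with constant 0.0033 L mol⁻¹ min⁻¹ times c(substrate). Freezing c(substrate) at its charge gives 3.30 × 10⁻⁴ min⁻¹, slower than isomerisation. The inverse of the sum, 0.716 d, is the drain time: the mean life of target with substrate frozen at its charge.

The other time is the birth window W, the span over which target has been forming. With steady formation, no return from isomer, each side product taken at the one target it consumed rather than at the weight the asked share gives it, and a window longer than the drain time, target stands near T/W of all it became. Monday's tube ages its mixture as Friday's flask does, so both have the window 3.0 d, and I reckon 23.9%. In Saturday's flask, coupling partner arrives on average at the middle of its dosing, so I take the span from there to the end, 1.80 d, as a rough window, reckon 39.8% and put Saturday's first. I leave Thursday's tank unreckoned, and my reckoning stops there.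

The forecast names Saturday's, with 39% there, 32% for Monday's, 32% for Friday's and 27.5% for Thursday's, on the grounds that “target forms later and has less time to isomerise”. Its Friday's figure is higher than mine.

The simulation gives Saturday's with 39.5%, then 32.2% for Monday's, 32.2% for Friday's and 27.4% for Thursday's. Saturday's flask still holds 53.5% of its charged substrate at 3.00 d. Read backwards, the drain time over 39.5% makes Saturday's effective window 1.81 d, a figure fitted to that result. In the neighbouring flask, Saturday's with 0.17 M of substrate, the drain time shrinks to 0.578 d, and that window then gives 31.9%, where the simulation gives 29.2%.

The constants stand for no real mixture; no experiment stands behind them.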